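**Retrosynthetic overview**
- Chain carbons are counted c1–c11 from ring C (the Z-ylidenebutenolide) to ring A. The last disconnection is c1=C5 of ring C: vinylogous aldol–elimination between the c1 aldehyde of a ring A polyenynal and a ring B butenolide, then global desilylation.
- The strategy rests on the methyl-branched E-enyne ring A–c11≡c10–c9(CH3)=c8H. It is the syn adduct of CH3 and a metal across the free triple bond of a ring A buta-1,3-diyne, so methylalumination and palladium coupling with the c1–c7 iodotriene make c9–CH3 and c7–c8.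
- Ring A diyne: actinol → enol triflate → Sonogashira with mono-silylated butadiyne. Iodotriene: propargyl alcohol → methylalumination/iodination → enyne extension → hydrozirconation/iodination.
- Ring B: actinol inverted at its carbinol carbon → enol triflate → ethynyl → hydroxyl-directed epoxidation → anti hydrolysis at C5 (5,6-trans-diol) → hydrostannation → Stille coupling with 3-bromofuran-2(5H)-one (ring C).
- No ring is closed anywhere: rings A and B are carried from actinol, ring C from furan-2(5H)-one.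

Key step: step 11

Remark: ring B locants follow carotenoid usage (C1 = CMe2, C3 = CHOH, C5 = C(CH3)OH, C6 = carbinol carbon bearing the side chain); the SMILES places C3–OH of ring B on the face opposite to the ring A carbinol (both read R only because the CIP ranks differ), so the actinol used for ring B is inverted first (step 14), and 3-bromofuran-2(5H)-one is prepared rather than bought.

**Ring A diyne**

Step 1
Reactants: 1 (4R,6R)-4-hydroxy-2,2,6-trimethylcyclohexan-1-one (actinol)
Product: 2 (4R,6R)-4-[(tert-butyldimethylsilyl)oxy]-2,2,6-trimethylcyclohexan-1-one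
Conditions: TBSCl, imidazole, DMF, rt
Reagents that add atoms: tert-butyldimethylsilyl chloride, CC(C)(C)[Si](C)(C)Cl
Why: Imidazole-promoted silylation of an unhindered secondary alcohol; the ketone and both stereocentres are untouched.

Step 2
Reactants: 2 (4R,6R)-4-[(tert-butyldimethylsilyl)oxy]-2,2,6-trimethylcyclohexan-1-one
Product: 4 (4R)-4-[(tert-butyldimethylsilyl)oxy]-2,6,6-trimethylcyclohex-1-en-1-yl trifluoromethanesulfonate (ring A triflate), via lithium enolate 3 (not isolated)
Conditions: LiN(iPr)2, THF, −78 °C; then PhNTf2, −78 °C → rt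
Reagents that add atoms: N-phenylbis(trifluoromethanesulfonimide), O=S(=O)(N(c1ccccc1)S(=O)(=O)C(F)(F)F)C(F)(F)F
Why: Only C6 carries an α-hydrogen, so a single enolate forms and is O-sulfonylated (enolate triflation); C6 becomes sp2 and the carbinol centre is not affected.

Step 3
Reactants: 5 1,4-bis(trimethylsilyl)buta-1,3-diyne
Product: 7 buta-1,3-diyn-1-yl(trimethyl)silane, via lithium silylbutadiynide 6 (not isolated)
Conditions: MeLi·LiBr, Et2O, rt; then H2O, 0 °C; kept as an ethereal solution
Reagents that add atoms: none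
Why: Selective mono-desilylation: MeLi cleaves one alkynyl C–Si bond, the resulting acetylide resists a second attack, and protonation should give the mono-protected diyne.

Step 4
Reactants: 4 ring A triflate; 7 buta-1,3-diyn-1-yl(trimethyl)silane
Product: 8 tert-butyldimethyl({(1R)-3,5,5-trimethyl-4-[4-(trimethylsilyl)buta-1,3-diyn-1-yl]cyclohex-3-en-1-yl}oxy)silane
Conditions: Pd(PPh3)4 (cat.), CuI (cat.), iPr2NH, DMF, rt → 50 °C, degassed
Reagents that add atoms: none
Why: Sonogashira coupling of an enol triflate with a terminal alkyne; the silyl cap on the far alkyne prevents oligomerisation and the allylic gem-dimethyl group only slows oxidative addition.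

Step 5
Reactants: 8 silylated ring A diyne
Product: 9 ({(1R)-4-(buta-1,3-diyn-1-yl)-3,5,5-trimethylcyclohex-3-en-1-yl}oxy)(tert-butyl)dimethylsilane (ring A terminal diyne)
Conditions: K2CO3 (cat.), MeOH/THF, 0 °C; used at once
Reagents that add atoms: none
Why: Methoxide-catalysed protodesilylation of the alkynylsilane is much faster than attack on the secondary TBS ether, so the terminal 1,3-diyne should form cleanly.

**Iodotriene**

Step 6
Reactants: 10 prop-2-yn-1-ol; 11 trimethylaluminium
Product: 13 (E)-3-iodo-2-methylprop-2-en-1-ol, via alkenylalane alkoxide 12 (not isolated)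
Conditions: Cp2ZrCl2 (cat.), ClCH2CH2Cl, 0 °C → rt; then I2, THF, −30 → 0 °C; aqueous work-up
Reagents that add atoms: trimethylaluminium (11), C[Al](C)C; iodine, [I][I]
Why: Zirconium-catalysed methylalumination adds CH3 and Al syn across the alkyne with Al on the terminal carbon, and iodinolysis of the C–Al bond with retention should give the E iodide.

Step 7
Reactants: 13 (E)-3-iodo-2-methylprop-2-en-1-ol
Product: 14 triethyl{[(E)-3-iodo-2-methylprop-2-en-1-yl]oxy}silane
Conditions: TESCl, imidazole, CH2Cl2, 0 °C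
Reagents that add atoms: triethylsilyl chloride, CC[Si](CC)(CC)Cl
Why: Standard silylation of a primary allylic alcohol; TES is chosen because it can later be removed beside the ring A TBS ether.

Step 8
Reactants: 7 buta-1,3-diyn-1-yl(trimethyl)silane; 14 triethyl{[(E)-3-iodo-2-methylprop-2-en-1-yl]oxy}silane
Product: 17 triethyl{[(2E,4E)-2-methyl-7-(trimethylsilyl)hepta-2,4-dien-6-yn-1-yl]oxy}silane, via enynylzirconocene chloride 15 (not isolated), via enynylzinc chloride 16 (not isolated)
Conditions: Cp2Zr(H)Cl, THF, rt; then ZnCl2, Pd(PPh3)4 (cat.), THF, rt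
Reagents that add atoms: none
Why: Hydrozirconation adds H–Zr syn to the unsilylated triple bond with Zr on the terminal carbon, and zinc-assisted Negishi coupling with the alkenyl iodide retains the geometry of both partners.

Step 9
Reactants: 17 silylated dienyne
Product: 18 triethyl{[(2E,4E)-2-methylhepta-2,4-dien-6-yn-1-yl]oxy}silane
Conditions: K2CO3 (cat.), MeOH, 0 °C, short contact time
Reagents that add atoms: none
Why: Base-catalysed protodesilylation of the alkynylsilane; brief exposure at 0 °C should spare the primary TES ether.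

Step 10
Reactants: 18 terminal dienyne
Product: 20 triethyl{[(2E,4E,6E)-7-iodo-2-methylhepta-2,4,6-trien-1-yl]oxy}silane (iodotriene), via trienylzirconocene chloride 19 (not isolated)
Conditions: Cp2Zr(H)Cl, THF, rt, dark; then I2, 0 °C
Reagents that add atoms: iodine, [I][I]
Why: Hydrozirconation of the terminal alkyne (syn, Zr terminal; the internal conjugated alkenes do not react) and iodinolysis with retention should give the all-E iodotriene.

**Key step and polyenynal**

Step 11
Reactants: 9 ring A terminal diyne; 11 trimethylaluminium; 20 iodotriene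
Product: 23 tert-butyldimethyl({(1R)-3,5,5-trimethyl-4-[(3E,5E,7E,9E)-3,10-dimethyl-11-(triethylsilyloxy)undeca-3,5,7,9-tetraen-1-yn-1-yl]cyclohex-3-en-1-yl}oxy)silane (ring A tetraenyne bis-silyl ether), via alkenyldimethylalane 21 (not isolated), via alkenylzinc chloride 22 (not isolated)
Conditions: 11 (excess), Cp2ZrCl2, ClCH2CH2Cl, 0 °C → rt; volatiles removed in vacuo; then ZnCl2, THF; 20, Pd(PPh3)4 (cat.), rt, dark
Reagents that add atoms: trimethylaluminium (11), C[Al](C)C
Why: Me3Al and Cp2ZrCl2 form a chloride-bridged methylzirconium–aluminium species that adds CH3 and metal across the free triple bond of 9 in one syn step, methyl to the internal carbon c9 and the metal (aluminium after exchange) to the terminal carbon c8, giving alane 21; ZnCl2 converts 21 into alkenylzinc 22, zerovalent palladium inserts into the C–I bond of 20, accepts the alkenyl group from zinc and forms c7–c8 by reductive elimination. The closest known reaction type is zirconium-catalysed methylalumination of terminal alkynes, conjugated enynes and diynes included, followed by zinc-assisted palladium-catalysed alkenyl–alkenyl (Negishi) coupling. No ring is closed and no stereocentre is formed; the ring A carbinol centre is remote and unchanged. The step needs methyl on c9 rather than c8, syn delivery (which fixes the E geometry of c8=c9, methyl and c7 cis) and reaction at the terminal rather than the internal triple bond: the terminal alkyne is sterically open, whereas c10≡c11 is disubstituted and shielded by the ring A gem-dimethyl and vinylic methyl groups, and disubstituted alkynes are carbometalated far more slowly. Both palladium steps retain alkene geometry, so the E,E,E-triene of 20 and the new trisubstituted alkene should be transferred unchanged. Excess Me3Al is stripped before the coupling so that methyl transfer to 20 does not compete, and both silyl ethers tolerate the Lewis acids at room temperature.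

Step 12
Reactants: 23 ring A tetraenyne bis-silyl ether
Product: 24 (2E,4E,6E,8E)-11-{(4R)-4-[(tert-butyldimethylsilyl)oxy]-2,6,6-trimethylcyclohex-1-en-1-yl}-2,9-dimethylundeca-2,4,6,8-tetraen-10-yn-1-ol
Conditions: HF·pyridine, pyridine, THF, 0 °C, dark
Reagents that add atoms: none
Why: Fluoride cleaves the primary triethylsilyl ether much faster than the hindered secondary TBS ether, and the buffered medium avoids ionisation of the polyenyl allylic alcohol.

Step 13
Reactants: 24 tetraenynol
Product: 25 (2E,4E,6E,8E)-11-{(4R)-4-[(tert-butyldimethylsilyl)oxy]-2,6,6-trimethylcyclohex-1-en-1-yl}-2,9-dimethylundeca-2,4,6,8-tetraen-10-ynal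
Conditions: MnO2, CH2Cl2, rt, dark
Reagents that add atoms: none
Why: MnO2 oxidises allylic alcohols selectively to enals and should leave the polyenyne and the silyl ether alone.

**Ring B butenolide**

Step 14
Reactants: 1 (4R,6R)-4-hydroxy-2,2,6-trimethylcyclohexan-1-one (actinol)
Product: 26 (1S,3R)-3,5,5-trimethyl-4-oxocyclohexyl benzoate
Conditions: PhCO2H, PPh3, DIAD, THF, 0 °C → rt
Reagents that add atoms: benzoic acid, O=C(O)c1ccccc1
Why: Mitsunobu reaction: SN2 displacement of the activated hydroxyl by benzoate inverts the carbinol carbon and so sets the configuration that ring B needs at C3.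

Step 15
Reactants: 26 (1S,3R)-3,5,5-trimethyl-4-oxocyclohexyl benzoate
Product: 27 (1S)-3,5,5-trimethyl-4-{[(trifluoromethyl)sulfonyl]oxy}cyclohex-3-en-1-yl benzoate
Conditions: Tf2O, 2,6-di-tert-butyl-4-methylpyridine, CH2Cl2, 0 °C → rt
Reagents that add atoms: trifluoromethanesulfonic anhydride, O=S(=O)(OS(=O)(=O)C(F)(F)F)C(F)(F)F
Why: Enol triflate formation by O-sulfonylation of the ketone and loss of its only α-hydrogen to a hindered pyridine base; these non-basic conditions leave the benzoate intact.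

Step 16
Reactants: 27 ring B triflate benzoate; 28 ethynyltrimethylsilane
Product: 29 (1S)-3,5,5-trimethyl-4-[(trimethylsilyl)ethynyl]cyclohex-3-en-1-yl benzoate
Conditions: Pd(PPh3)4 (cat.), CuI (cat.), Et3N, DMF, 50 °C
Reagents that add atoms: none
Why: Sonogashira coupling of the enol triflate as in step 4; the benzoate tolerates the amine base.

Step 17
Reactants: 29 silylated enyne benzoate
Product: 30 (1S)-4-ethynyl-3,5,5-trimethylcyclohex-3-en-1-ol
Conditions: K2CO3, MeOH, rt
Reagents that add atoms: none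
Why: Methanolysis should remove the benzoate (transesterification) and the alkynyl silyl group in one operation.

Step 18
Reactants: 30 (1S)-4-ethynyl-3,5,5-trimethylcyclohex-3-en-1-ol
Product: 31 (1R,3R,6R)-6-ethynyl-1,5,5-trimethyl-7-oxabicyclo[4.1.0]heptan-3-ol (epoxide cis to the hydroxyl)
Conditions: VO(acac)2 (cat.), tBuOOH, toluene, 0 °C → rt
Reagents that add atoms: tert-butyl hydroperoxide, CC(C)(C)OO
Why: Vanadium-catalysed hydroxyl-directed epoxidation of a homoallylic cyclohexenol: the vanadate ester of the C3 hydroxyl delivers the peroxide oxygen to the face of C5=C6 on which the hydroxyl sits, setting C5 and C6 cis to C3–OH, and the triple bond is not oxidised.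

Step 19
Reactants: 31 cis-epoxy alcohol
Product: 32 (1R,2S,4R)-1-ethynyl-2,6,6-trimethylcyclohexane-1,2,4-triol (C5–OH trans to C6–OH; C6–OH cis to C3–OH)
Conditions: HClO4 (cat.), THF/H2O, 0 °C → rt
Reagents that add atoms: water, O
Why: Acid-catalysed epoxide hydrolysis with anti (Fürst–Plattner diaxial) opening: water should attack C5, because positive charge at C6 is disfavoured by the alkynyl group and two quaternary neighbours and only attack at C5 passes through the chair with C3–OH equatorial, so C5 is inverted and C6 keeps its oxygen.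

Step 20
Reactants: 32 ethynyl triol
Product: 33 (1R,2S,4R)-4-[(tert-butyldimethylsilyl)oxy]-1-ethynyl-2,6,6-trimethylcyclohexane-1,2-diol
Conditions: TBSCl, imidazole, DMF, rt
Reagents that add atoms: tert-butyldimethylsilyl chloride, CC(C)(C)[Si](C)(C)Cl
Why: Chemoselective silylation: only the secondary alcohol reacts, the two tertiary alcohols being too hindered for TBSCl.

Step 21
Reactants: 33 C3-silylated ethynyl diol
Product: 34 (1R,2S,4R)-4-[(tert-butyldimethylsilyl)oxy]-1-ethynyl-2,6,6-trimethyl-1,2-bis[(trimethylsilyl)oxy]cyclohexane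
Conditions: TMSOTf, 2,6-lutidine, CH2Cl2, −78 → 0 °C
Reagents that add atoms: trimethylsilyl trifluoromethanesulfonate, C[Si](C)(C)OS(=O)(=O)C(F)(F)F
Why: Silyl triflate with a pyridine base is reactive enough to cap both hindered tertiary alcohols with the small TMS group, masking them for the Lewis-acidic and basic steps ahead.

Step 22
Reactants: 34 fully silylated ethynyl ring B
Product: 35 tributyl{(E)-2-[(1S,2S,4R)-4-[(tert-butyldimethylsilyl)oxy]-2,6,6-trimethyl-1,2-bis[(trimethylsilyl)oxy]cyclohexyl]ethenyl}stannane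
Conditions: Bu3SnH, PdCl2(PPh3)2 (cat.), THF, 0 °C
Reagents that add atoms: tributyltin hydride, CCCC[SnH](CCCC)CCCC
Why: Palladium-catalysed hydrostannation adds H–Sn syn across the terminal alkyne, and the fully substituted propargylic carbon steers tin to the terminal carbon, so the E-alkenylstannane should result.

Step 23
Reactants: 36 furan-2(5H)-one
Product: 38 3-bromofuran-2(5H)-one, via trans-3,4-dibromodihydrofuran-2(3H)-one 37 (not isolated)
Conditions: Br2, CH2Cl2, 0 °C → rt; then Et3N, 0 °C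
Reagents that add atoms: bromine, BrBr
Why: Bromine addition to the enoate followed by amine-induced loss of HBr (acidic α-hydrogen, β-bromide leaves) is the standard addition–elimination route to an α-bromobutenolide.

Step 24
Reactants: 35 ring B alkenylstannane; 38 3-bromofuran-2(5H)-one
Product: 39 3-{(E)-2-[(1S,2S,4R)-4-[(tert-butyldimethylsilyl)oxy]-2,6,6-trimethyl-1,2-bis[(trimethylsilyl)oxy]cyclohexyl]ethenyl}furan-2(5H)-one (ring B butenolide)
Conditions: Pd2(dba)3 (cat.), AsPh3, CuI (cat.), NMP, rt → 45 °C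
Reagents that add atoms: none
Why: Stille coupling of an alkenylstannane with an α-bromo enoate under neutral conditions, with retention of the E geometry; the base-sensitive butenolide survives.

**Endgame**

Step 25
Reactants: 25 ring A tetraenynal; 39 ring B butenolide
Product: 42 tetrasilyl ether of the target (ring A 3-OTBS; ring B 3-OTBS and 5,6-bis-OTMS; Z-ylidenebutenolide), via silyloxyfuran 40 (not isolated), via silylated aldol adduct 41 (not isolated)
Conditions: TBSOTf, iPr2NEt, CH2Cl2, 0 °C → rt; then DBU, rt, dark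
Reagents that add atoms: none
Why: One-pot vinylogous Mukaiyama aldol–elimination: silyl triflate and amine convert the butenolide into its 2-silyloxyfuran, which adds through C5 to the triflate-activated aldehyde, and DBU then removes the C5 proton and expels silanolate (E1cB) to give the thermodynamically preferred Z-ylidenebutenolide with the chain syn to the ring oxygen.

Step 26
Reactants: 42 tetrasilyl ether of the target
Product: 43 CNP0163979.2 (target)
Conditions: HF·pyridine, pyridine, THF, 0 °C → rt, dark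
Reagents that add atoms: none
Why: Fluoride-mediated global desilylation removes the two secondary TBS and two tertiary TMS ethers under buffered conditions that should spare the ylidenebutenolide and the polyene; no stereocentre is touched.

**Compound list**

1 | (4R,6R)-4-hydroxy-2,2,6-trimethylcyclohexan-1-one (actinol) | C[C@@H]1C[C@@H](O)CC(C)(C)C1=O | starting material
2 | (4R,6R)-4-[(tert-butyldimethylsilyl)oxy]-2,2,6-trimethylcyclohexan-1-one | C[C@@H]1C[C@@H](O[Si](C)(C)C(C)(C)C)CC(C)(C)C1=O | intermediate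
3 | lithium enolate of 2 | CC1=C(O[Li])C(C)(C)C[C@H](O[Si](C)(C)C(C)(C)C)C1 | intermediate
4 | (4R)-4-[(tert-butyldimethylsilyl)oxy]-2,6,6-trimethylcyclohex-1-en-1-yl trifluoromethanesulfonate | CC1=C(OS(=O)(=O)C(F)(F)F)C(C)(C)C[C@H](O[Si](C)(C)C(C)(C)C)C1 | intermediate
5 | 1,4-bis(trimethylsilyl)buta-1,3-diyne | C[Si](C)(C)C#CC#C[Si](C)(C)C | starting material
6 | lithium 4-(trimethylsilyl)buta-1,3-diyn-1-ide | [Li]C#CC#C[Si](C)(C)C | intermediate
7 | buta-1,3-diyn-1-yl(trimethyl)silane | C#CC#C[Si](C)(C)C | intermediate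
8 | tert-butyldimethyl({(1R)-3,5,5-trimethyl-4-[4-(trimethylsilyl)buta-1,3-diyn-1-yl]cyclohex-3-en-1-yl}oxy)silane | CC1=C(C#CC#C[Si](C)(C)C)C(C)(C)C[C@H](O[Si](C)(C)C(C)(C)C)C1 | intermediate
9 | ({(1R)-4-(buta-1,3-diyn-1-yl)-3,5,5-trimethylcyclohex-3-en-1-yl}oxy)(tert-butyl)dimethylsilane | CC1=C(C#CC#C)C(C)(C)C[C@H](O[Si](C)(C)C(C)(C)C)C1 | intermediate
10 | prop-2-yn-1-ol | C#CCO | starting material
11 | trimethylaluminium | C[Al](C)C | starting material
12 | dimethylaluminium (E)-3-(dimethylalumanyl)-2-methylprop-2-en-1-olate | C[Al](C)/C=C(C)/CO[Al](C)C | intermediate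
13 | (E)-3-iodo-2-methylprop-2-en-1-ol | OC/C(C)=C/I | intermediate
14 | triethyl{[(E)-3-iodo-2-methylprop-2-en-1-yl]oxy}silane | CC[Si](CC)(CC)OC/C(C)=C/I | intermediate
15 | chlorobis(cyclopentadienyl)[(E)-4-(trimethylsilyl)but-1-en-3-yn-1-yl]zirconium | C[Si](C)(C)C#C/C=C/[Zr](Cl)(C1C=CC=C1)C1C=CC=C1 | intermediate
16 | chloro[(E)-4-(trimethylsilyl)but-1-en-3-yn-1-yl]zinc | C[Si](C)(C)C#C/C=C/[Zn]Cl | intermediate
17 | triethyl{[(2E,4E)-2-methyl-7-(trimethylsilyl)hepta-2,4-dien-6-yn-1-yl]oxy}silane | C[Si](C)(C)C#C/C=C/C=C(C)/CO[Si](CC)(CC)CC | intermediate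
18 | triethyl{[(2E,4E)-2-methylhepta-2,4-dien-6-yn-1-yl]oxy}silane | C#C/C=C/C=C(C)/CO[Si](CC)(CC)CC | intermediate
19 | chlorobis(cyclopentadienyl)[(1E,3E,5E)-6-methyl-7-(triethylsilyloxy)hepta-1,3,5-trien-1-yl]zirconium | Cl[Zr](/C=C/C=C/C=C(C)/CO[Si](CC)(CC)CC)(C1C=CC=C1)C1C=CC=C1 | intermediate
20 | triethyl{[(2E,4E,6E)-7-iodo-2-methylhepta-2,4,6-trien-1-yl]oxy}silane | I/C=C/C=C/C=C(C)/CO[Si](CC)(CC)CC | intermediate
21 | [(1E)-4-{(4R)-4-[(tert-butyldimethylsilyl)oxy]-2,6,6-trimethylcyclohex-1-en-1-yl}-2-methylbut-1-en-3-yn-1-yl]dimethylalumane | CC1=C(C#C/C(C)=C/[Al](C)C)C(C)(C)C[C@H](O[Si](C)(C)C(C)(C)C)C1 | intermediate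
22 | chloro[(1E)-4-{(4R)-4-[(tert-butyldimethylsilyl)oxy]-2,6,6-trimethylcyclohex-1-en-1-yl}-2-methylbut-1-en-3-yn-1-yl]zinc | CC1=C(C#C/C(C)=C/[Zn]Cl)C(C)(C)C[C@H](O[Si](C)(C)C(C)(C)C)C1 | intermediate
23 | tert-butyldimethyl({(1R)-3,5,5-trimethyl-4-[(3E,5E,7E,9E)-3,10-dimethyl-11-(triethylsilyloxy)undeca-3,5,7,9-tetraen-1-yn-1-yl]cyclohex-3-en-1-yl}oxy)silane | CC1=C(C#C/C(C)=C/C=C/C=C/C=C(C)/CO[Si](CC)(CC)CC)C(C)(C)C[C@H](O[Si](C)(C)C(C)(C)C)C1 | intermediate
24 | (2E,4E,6E,8E)-11-{(4R)-4-[(tert-butyldimethylsilyl)oxy]-2,6,6-trimethylcyclohex-1-en-1-yl}-2,9-dimethylundeca-2,4,6,8-tetraen-10-yn-1-ol | CC1=C(C#C/C(C)=C/C=C/C=C/C=C(C)/CO)C(C)(C)C[C@H](O[Si](C)(C)C(C)(C)C)C1 | intermediate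
25 | (2E,4E,6E,8E)-11-{(4R)-4-[(tert-butyldimethylsilyl)oxy]-2,6,6-trimethylcyclohex-1-en-1-yl}-2,9-dimethylundeca-2,4,6,8-tetraen-10-ynal | CC1=C(C#C/C(C)=C/C=C/C=C/C=C(C)/C=O)C(C)(C)C[C@H](O[Si](C)(C)C(C)(C)C)C1 | intermediate
26 | (1S,3R)-3,5,5-trimethyl-4-oxocyclohexyl benzoate | C[C@@H]1C[C@H](OC(=O)c2ccccc2)CC(C)(C)C1=O | intermediate
27 | (1S)-3,5,5-trimethyl-4-{[(trifluoromethyl)sulfonyl]oxy}cyclohex-3-en-1-yl benzoate | CC1=C(OS(=O)(=O)C(F)(F)F)C(C)(C)C[C@@H](OC(=O)c2ccccc2)C1 | intermediate
28 | ethynyltrimethylsilane | C#C[Si](C)(C)C | starting material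
29 | (1S)-3,5,5-trimethyl-4-[(trimethylsilyl)ethynyl]cyclohex-3-en-1-yl benzoate | CC1=C(C#C[Si](C)(C)C)C(C)(C)C[C@@H](OC(=O)c2ccccc2)C1 | intermediate
30 | (1S)-4-ethynyl-3,5,5-trimethylcyclohex-3-en-1-ol | CC1=C(C#C)C(C)(C)C[C@@H](O)C1 | intermediate
31 | (1R,3R,6R)-6-ethynyl-1,5,5-trimethyl-7-oxabicyclo[4.1.0]heptan-3-ol | C#C[C@]12C(C)(C)C[C@@H](O)C[C@@]1(C)O2 | intermediate
32 | (1R,2S,4R)-1-ethynyl-2,6,6-trimethylcyclohexane-1,2,4-triol | C#C[C@]1(O)C(C)(C)C[C@@H](O)C[C@]1(C)O | intermediate
33 | (1R,2S,4R)-4-[(tert-butyldimethylsilyl)oxy]-1-ethynyl-2,6,6-trimethylcyclohexane-1,2-diol | C#C[C@]1(O)C(C)(C)C[C@@H](O[Si](C)(C)C(C)(C)C)C[C@]1(C)O | intermediate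
34 | (1R,2S,4R)-4-[(tert-butyldimethylsilyl)oxy]-1-ethynyl-2,6,6-trimethyl-1,2-bis[(trimethylsilyl)oxy]cyclohexane | C#C[C@]1(O[Si](C)(C)C)C(C)(C)C[C@@H](O[Si](C)(C)C(C)(C)C)C[C@]1(C)O[Si](C)(C)C | intermediate
35 | tributyl{(E)-2-[(1S,2S,4R)-4-[(tert-butyldimethylsilyl)oxy]-2,6,6-trimethyl-1,2-bis[(trimethylsilyl)oxy]cyclohexyl]ethenyl}stannane | CCCC[Sn](CCCC)(CCCC)/C=C/[C@]1(O[Si](C)(C)C)C(C)(C)C[C@@H](O[Si](C)(C)C(C)(C)C)C[C@]1(C)O[Si](C)(C)C | intermediate
36 | furan-2(5H)-one | O=C1OCC=C1 | starting material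
37 | trans-3,4-dibromodihydrofuran-2(3H)-one (racemic, one enantiomer drawn) | O=C1OC[C@@H](Br)[C@@H]1Br | intermediate
38 | 3-bromofuran-2(5H)-one | O=C1OCC=C1Br | intermediate
39 | 3-{(E)-2-[(1S,2S,4R)-4-[(tert-butyldimethylsilyl)oxy]-2,6,6-trimethyl-1,2-bis[(trimethylsilyl)oxy]cyclohexyl]ethenyl}furan-2(5H)-one | O=C1OCC=C1/C=C/[C@]2(O[Si](C)(C)C)C(C)(C)C[C@@H](O[Si](C)(C)C(C)(C)C)C[C@]2(C)O[Si](C)(C)C | intermediate
40 | 2-[(tert-butyldimethylsilyl)oxy]furan derived from 39 (3-alkenyl-2-silyloxyfuran) | CC(C)(C)[Si](C)(C)Oc1occc1/C=C/[C@]2(O[Si](C)(C)C)C(C)(C)C[C@@H](O[Si](C)(C)C(C)(C)C)C[C@]2(C)O[Si](C)(C)C | intermediate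
41 | O-silylated vinylogous aldol adduct of 25 and 40 (mixture of epimers at the two new carbons) | CC1=C(C#C/C(C)=C/C=C/C=C/C=C(C)/C(O[Si](C)(C)C(C)(C)C)C2C=C(/C=C/[C@]3(O[Si](C)(C)C)C(C)(C)C[C@@H](O[Si](C)(C)C(C)(C)C)C[C@]3(C)O[Si](C)(C)C)C(=O)O2)C(C)(C)C[C@H](O[Si](C)(C)C(C)(C)C)C1 | intermediate
42 | tetrasilyl ether of the target (ring A 3-OTBS; ring B 3-OTBS, 5,6-bis-OTMS) | CC1=C(C#C/C(C)=C/C=C/C=C/C=C(C)/C=C2C=C(/C=C/[C@]3(O[Si](C)(C)C)C(C)(C)C[C@@H](O[Si](C)(C)C(C)(C)C)C[C@]3(C)O[Si](C)(C)C)C(=O)O/2)C(C)(C)C[C@H](O[Si](C)(C)C(C)(C)C)C1 | intermediate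
43 | CNP0163979.2: (5Z)-3-{(E)-2-[(1S,2S,4R)-1,2,4-trihydroxy-2,6,6-trimethylcyclohexyl]ethenyl}-5-{(2E,4E,6E,8E)-11-[(4R)-4-hydroxy-2,6,6-trimethylcyclohex-1-en-1-yl]-2,9-dimethylundeca-2,4,6,8-tetraen-10-yn-1-ylidene}furan-2(5H)-one | CC1=C(C#C/C(C)=C/C=C/C=C/C=C(C)/C=C2C=C(/C=C/[C@]3(O)C(C)(C)C[C@@H](O)C[C@]3(C)O)C(=O)O/2)C(C)(C)C[C@H](O)C1 | target

**Step count and risks**

Total steps: 26. Longest linear sequence: 12 steps (14–22, 24, 25, 26; actinol 1 through ring B to 43). The ring A arm (1, 2, 4, 5, 11–13, 25, 26) is 9 steps and the iodotriene arm (6–13, 25, 26) is 10.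

Steps most likely to fail:

1. Step 19 (epoxide hydrolysis). Water may enter at the propargylic carbon C6, or the developing C5 cation may lose a proton or trigger a 1,2-shift before it is captured. Fallback: the opening is done on a glycidic ester, where C6 is α to a carbonyl and cannot ionise, and the alkyne is made afterwards. It sets out from triflate 27. Palladium-catalysed methoxycarbonylation (Pd(OAc)2, PPh3, CO, MeOH, Et3N) would give methyl (4S)-4-(benzoyloxy)-2,6,6-trimethylcyclohex-1-ene-1-carboxylate F1. K2CO3/MeOH cleaves only the benzoate to give the hydroxy ester F2. VO(acac)2/tBuOOH gives the cis epoxy ester F3, and aqueous HClO4 opens it at C5 to the trihydroxy ester F4. TBSCl/imidazole gives the C3 silyl ether F5, and TMSOTf/2,6-lutidine gives the bis(trimethylsilyl) ether F6. iBu2AlH reduces the ester to the primary alcohol F7, and Dess–Martin periodinane gives the aldehyde F8. Lithiated (trimethylsilyl)diazomethane (Colvin rearrangement) turns the aldehyde into the terminal alkyne, returning to the route at 34.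

2. Step 11 (key step). The ring A enediyne may be carbometalated unselectively or oligomerise under Me3Al/Cp2ZrCl2, or the alkenylmetal may couple slowly so that methyl transfer to the iodide competes. Fallback: the methylalumination is moved to the small diyne 7 and ring A is attached last. It sets out from 7, 11 and 20. Methylalumination of the free triple bond of 7 would give the silylated enynylalane F9; ZnCl2 gives the enynylzinc chloride F10, and Pd(PPh3)4-catalysed coupling with 20 gives the silylated tetraenyne F11. K2CO3/MeOH gives the terminal tetraenyne F12, and Sonogashira coupling of this alkyne with triflate 4 returns to the route at 23.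

3. Step 25 (vinylogous aldol–elimination). The silyl triflate may strip the tertiary TMS ethers or ionise the hindered ring B carbinol, the extended silyloxyfuran 40 may react sluggishly at C5, and the elimination may give E/Z mixtures. Fallback: the ylidenebutenolide is built on the simple bromobutenolide and ring B is coupled last, so that ring B never meets silyl triflate or DBU. It sets out from aldehyde 25 and bromobutenolide 38. TBSOTf/iPr2NEt would give the bromosilyloxyfuran F13, which adds to 25 to give the silylated bromo aldol adduct F14. DBU (with iodine-catalysed equilibration if needed) gives the Z-bromo-ylidenebutenolide F15, and Stille coupling with stannane 35 (Pd2(dba)3, AsPh3, CuI) returns to the route at 42.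

**Further compounds**

F1 | step 19 | methyl (4S)-4-(benzoyloxy)-2,6,6-trimethylcyclohex-1-ene-1-carboxylate | CC1=C(C(=O)OC)C(C)(C)C[C@@H](OC(=O)c2ccccc2)C1
F2 | step 19 | methyl (4S)-4-hydroxy-2,6,6-trimethylcyclohex-1-ene-1-carboxylate | CC1=C(C(=O)OC)C(C)(C)C[C@@H](O)C1
F3 | step 19 | methyl (1R,3R,6S)-3-hydroxy-1,5,5-trimethyl-7-oxabicyclo[4.1.0]heptane-6-carboxylate (epoxide cis to the hydroxyl) | COC(=O)[C@]12C(C)(C)C[C@@H](O)C[C@@]1(C)O2
F4 | step 19 | methyl (1S,2S,4R)-1,2,4-trihydroxy-2,6,6-trimethylcyclohexane-1-carboxylate | COC(=O)[C@]1(O)C(C)(C)C[C@@H](O)C[C@]1(C)O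
F5 | step 19 | 4-O-TBS ether of F4 | COC(=O)[C@]1(O)C(C)(C)C[C@@H](O[Si](C)(C)C(C)(C)C)C[C@]1(C)O
F6 | step 19 | 4-O-TBS-1,2-bis-O-TMS ether of F4 | COC(=O)[C@]1(O[Si](C)(C)C)C(C)(C)C[C@@H](O[Si](C)(C)C(C)(C)C)C[C@]1(C)O[Si](C)(C)C
F7 | step 19 | primary alcohol from F6 (hydroxymethyl in place of ethynyl in 34) | OC[C@]1(O[Si](C)(C)C)C(C)(C)C[C@@H](O[Si](C)(C)C(C)(C)C)C[C@]1(C)O[Si](C)(C)C
F8 | step 19 | aldehyde from F7 (formyl in place of ethynyl in 34) | O=C[C@]1(O[Si](C)(C)C)C(C)(C)C[C@@H](O[Si](C)(C)C(C)(C)C)C[C@]1(C)O[Si](C)(C)C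
F9 | step 11 | dimethyl[(E)-2-methyl-4-(trimethylsilyl)but-1-en-3-yn-1-yl]alumane | C[Si](C)(C)C#C/C(C)=C/[Al](C)C
F10 | step 11 | chloro[(E)-2-methyl-4-(trimethylsilyl)but-1-en-3-yn-1-yl]zinc | C[Si](C)(C)C#C/C(C)=C/[Zn]Cl
F11 | step 11 | triethyl{[(2E,4E,6E,8E)-2,9-dimethyl-11-(trimethylsilyl)undeca-2,4,6,8-tetraen-10-yn-1-yl]oxy}silane | C[Si](C)(C)C#C/C(C)=C/C=C/C=C/C=C(C)/CO[Si](CC)(CC)CC
F12 | step 11 | triethyl{[(2E,4E,6E,8E)-2,9-dimethylundeca-2,4,6,8-tetraen-10-yn-1-yl]oxy}silane | C#C/C(C)=C/C=C/C=C/C=C(C)/CO[Si](CC)(CC)CC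
F13 | step 25 | [(3-bromofuran-2-yl)oxy](tert-butyl)dimethylsilane | CC(C)(C)[Si](C)(C)Oc1occc1Br
F14 | step 25 | O-silylated aldol adduct of 25 and F13 (mixture of epimers) | CC1=C(C#C/C(C)=C/C=C/C=C/C=C(C)/C(O[Si](C)(C)C(C)(C)C)C2C=C(Br)C(=O)O2)C(C)(C)C[C@H](O[Si](C)(C)C(C)(C)C)C1
F15 | step 25 | (5Z)-3-bromo-5-ylidenebutenolide of the ring A polyenyne (3-OTBS) | CC1=C(C#C/C(C)=C/C=C/C=C/C=C(C)/C=C2C=C(Br)C(=O)O/2)C(C)(C)C[C@H](O[Si](C)(C)C(C)(C)C)C1
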